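**Retrosynthetic overview**

1. Positions use germacrane numbering (lactone O on C8, angelate on C6, oxirane C4–C5, free carbinol C1). The last bond made is C1–C10, by Nozaki–Hiyama–Kishi closure of the ten-membered ring from a C1 aldehyde and a C10 alkenyl bromide.
2. The C6 angelate comes from Mitsunobu inversion of an erythro epoxy alcohol, itself from chelation-controlled reduction of a C6 epoxy ketone.
3. Key bond C6–C7: a photocatalytically generated α,β-epoxy acyl radical adds to the β-carbon of a C8-stereogenic butenolide, anti to the C8 side chain (sets C7). An acetoxymethyl group on C11 stands in for the later methylene, so the adduct cannot act as a radical acceptor.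
4. The butenolide comes from ring-closing metathesis of a 2-(acetoxymethyl)acrylate of (S)-5-bromohexa-1,5-dien-3-ol (acrolein, 2,3-dibromopropene, Sharpless kinetic resolution). The epoxy aldehyde comes from pent-4-yn-1-ol (carboalumination, Sharpless epoxidation).
5. Ring order: lactone (butenolide) first, oxirane on the side chain second, ten-membered carbocycle last.

Assumption: germacrane numbering as in line 1 (C10=C14 and C11=C13 are the methylenes, C15 the methyl); the target is then (1S,4R,5R,6S,7R,8S).

**Route**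

Step 1
Reactants: 1 acrolein (prop-2-enal); 2 2,3-dibromoprop-1-ene
Product: 3 rac-5-bromohexa-1,5-dien-3-ol
Conditions: In powder, THF–H2O (1:1), 20 °C
Reagents that add atoms: none
Why: Barbier allylation, in which the allylindium species from the allylic C–Br bond of 2 adds 1,2 to the enal and the vinylic bromide is kept for the final ring closure; the carbinol (later C8) is racemic here.

Step 2
Reactants: 3 rac-5-bromohexa-1,5-dien-3-ol
Product: 4 (3S)-5-bromohexa-1,5-dien-3-ol
Conditions: Ti(OiPr)4 (0.2 equiv), D-(−)-diisopropyl tartrate (0.3 equiv), t-BuOOH (0.6 equiv), 4 Å MS, CH2Cl2, −20 °C, to about 55 % conversion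
Reagents that add atoms: none
Why: Sharpless kinetic resolution, in which the D-tartrate catalyst epoxidises the (R)-alcohol fast and leaves the (S)-alcohol (at most 50 %) in high ee, as in the resolution of 1-alken-3-ols; this fixes C8.

Step 3
Reactants: 4 (3S)-5-bromohexa-1,5-dien-3-ol; 5 2-(bromomethyl)prop-2-enoic acid
Product: 7 (3S)-5-bromohexa-1,5-dien-3-yl 2-(acetoxymethyl)prop-2-enoate, via bromo ester 6 (not isolated)
Conditions: DCC, DMAP (5 mol %), CH2Cl2, 0 °C; then n-Bu4NOAc, 20 °C
Reagents that add atoms: tetrabutylammonium acetate, CC(=O)[O-].CCCC[N+](CCCC)(CCCC)CCCC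
Why: Steglich esterification followed by acetate displacement of the allylic bromide (SN2 and SN2' give the same product), which installs the acetoxymethyl carbon that becomes C13; C8 is not touched.

Step 4
Reactants: 7 (3S)-5-bromohexa-1,5-dien-3-yl 2-(acetoxymethyl)prop-2-enoate
Product: 8 [(5S)-5-(2-bromoprop-2-en-1-yl)-2-oxo-2,5-dihydrofuran-3-yl]methyl acetate
Conditions: second-generation Hoveyda–Grubbs catalyst (5 mol %), toluene, 80 °C, 0.01 M
Reagents that add atoms: none
Why: ring-closing metathesis between the vinyl group and the 2-substituted acrylate gives the butenolide with loss of ethene, as for methacrylates of allylic alcohols; the 2-bromoalkene is inert to the catalyst and C8 is not touched.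

Step 5
Reactants: 9 pent-4-yn-1-ol
Product: 10 triethyl(pent-4-yn-1-yloxy)silane
Conditions: Et3SiCl, imidazole, CH2Cl2, 0 → 20 °C
Reagents that add atoms: chlorotriethylsilane, CC[Si](Cl)(CC)CC
Why: silyl ether formation; the primary triethylsilyl ether survives steps 6–11 and is oxidised directly to the C1 aldehyde in step 12.

Step 6
Reactants: 10 triethyl(pent-4-yn-1-yloxy)silane
Product: 12 (2E)-3-methyl-6-(triethylsilyloxy)hex-2-en-1-ol, via alkenylalane 11 (not isolated)
Conditions: AlMe3, Cp2ZrCl2 (20 mol %), CH2Cl2, 0 → 20 °C; then n-BuLi, THF, −78 °C; (CH2O)n, → 20 °C; aq. Rochelle salt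
Reagents that add atoms: trimethylaluminium, C[Al](C)C; paraformaldehyde (as formaldehyde), C=O
Why: Negishi zirconium-catalysed syn-carboalumination puts the methyl group (C15) on the internal alkyne carbon, and hydroxymethylation of the alkenylaluminate with retention gives only the (E)-allylic alcohol (C4=C5 geometry, C6 carbon).

Step 7
Reactants: 12 (2E)-3-methyl-6-(triethylsilyloxy)hex-2-en-1-ol
Product: 13 {(2R,3R)-3-methyl-3-[3-(triethylsilyloxy)propyl]oxiran-2-yl}methanol
Conditions: Ti(OiPr)4 (10 mol %), D-(−)-diisopropyl tartrate (12 mol %), t-BuOOH, 4 Å MS, CH2Cl2, −20 °C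
Reagents that add atoms: tert-butyl hydroperoxide, CC(C)(C)OO
Why: Sharpless asymmetric epoxidation; the D-tartrate gives the (2R,3R) oxirane, the same sense as geraniol to (2R,3R)-2,3-epoxygeraniol, and so sets C4 and C5.

Step 8
Reactants: 13 {(2R,3R)-3-methyl-3-[3-(triethylsilyloxy)propyl]oxiran-2-yl}methanol
Product: 14 (2S,3R)-3-methyl-3-[3-(triethylsilyloxy)propyl]oxirane-2-carbaldehyde
Conditions: (n-Pr4N)[RuO4] (5 mol %), NMO, 4 Å MS, CH2Cl2, 20 °C
Reagents that add atoms: none
Why: Ley–Griffith oxidation gives the epoxy aldehyde under neutral conditions without opening the oxirane; the descriptor at C5 changes by priority only.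

Step 9 (key step)
Reactants: 14 (2S,3R)-3-methyl-3-[3-(triethylsilyloxy)propyl]oxirane-2-carbaldehyde; 8 [(5S)-5-(2-bromoprop-2-en-1-yl)-2-oxo-2,5-dihydrofuran-3-yl]methyl acetate
Product: 15 [(3RS,4R,5S)-5-(2-bromoprop-2-en-1-yl)-4-{(2S,3R)-3-methyl-3-[3-(triethylsilyloxy)propyl]oxirane-2-carbonyl}-2-oxooxolan-3-yl]methyl acetate
Conditions: (n-Bu4N)4[W10O32] (2 mol %), 14 (1.5 equiv), MeCN (0.1 M), 390 nm LED, 20 °C, Ar
Reagents that add atoms: none
Why: Proposed new method: excited decatungstate abstracts the formyl hydrogen of 14 (the weakest and most hydridic C–H); the resulting α,β-epoxy acyl σ-radical should be stable, since decarbonylation would give a strained oxiranyl radical and ring opening to a ketene plus an alkoxyl radical is uphill; it adds as a nucleophilic radical to the β-carbon (C7) of 8 anti to the C8 bromoallyl group, which sets the trans C7/C8 relationship, and back hydrogen transfer from the reduced tungstate to the α-lactone radical closes the cycle (C11 forms as a mixture that is removed in step 12); the closest known reactions are the decatungstate-photocatalysed Giese hydroacylation of electron-poor alkenes with aliphatic aldehydes and the trans-selective radical addition to 5-substituted furan-2(5H)-ones.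

Step 10
Reactants: 15 (keto lactone from step 9)
Product: 16 [(3RS,4S,5S)-5-(2-bromoprop-2-en-1-yl)-4-{(R)-hydroxy{(2R,3R)-3-methyl-3-[3-(triethylsilyloxy)propyl]oxiran-2-yl}methyl}-2-oxooxolan-3-yl]methyl acetate
Conditions: Zn(BH4)2, Et2O, −30 °C
Reagents that add atoms: none
Why: chelation-controlled reduction of an α,β-epoxy ketone (Nakata–Oishi): zinc bridges the carbonyl and oxirane oxygens and hydride enters from the side of the C5 hydrogen, giving the erythro (anti) epoxy alcohol, here (6R); the lactone and acetate are not reduced, and the ring descriptor 4S differs from 4R in 15 by priority only.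

Step 11
Reactants: 16 (erythro epoxy alcohol from step 10); 17 angelic acid [(2Z)-2-methylbut-2-enoic acid]
Product: 18 [(3RS,4R,5S)-5-(2-bromoprop-2-en-1-yl)-4-{(S)-[(2Z)-2-methylbut-2-enoyloxy]{(2R,3R)-3-methyl-3-[3-(triethylsilyloxy)propyl]oxiran-2-yl}methyl}-2-oxooxolan-3-yl]methyl acetate
Conditions: PPh3, DIAD, 17 (3 equiv), toluene, 0 → 20 °C
Reagents that add atoms: none
Why: Mitsunobu esterification proceeds with SN2 inversion at C6, so the erythro (6R) alcohol becomes the threo (6S) angelate of the target in the same step that installs the ester; the neutral conditions should leave the (Z)-acid geometry intact.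

Step 12
Reactants: 18 (angelate from step 11)
Product: 20 (S)-[(2S,3R)-2-(2-bromoprop-2-en-1-yl)-4-methylidene-5-oxooxolan-3-yl][(2R,3R)-3-methyl-3-(3-oxopropyl)oxiran-2-yl]methyl (2Z)-2-methylbut-2-enoate, via aldehyde acetate 19 (not isolated)
Conditions: (COCl)2, DMSO, CH2Cl2, −78 → −30 °C; Et3N, → 0 °C; then DBU (1.1 equiv), 0 °C, 15 min
Reagents that add atoms: none
Why: Swern conditions oxidise a primary triethylsilyl ether directly to the aldehyde (C1), and DBU then removes acetic acid by E1cB elimination to give the α-methylene lactone (C11=C13); no stereocentre is involved and the short, cold base treatment spares the angelate and C7.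

Step 13
Reactants: 20 (aldehyde alkenyl bromide from step 12)
Product: 21 (1S,4R,5R,6S,7R,8S)-4,5-epoxy-1-hydroxy-6-[(2Z)-2-methylbut-2-enoyloxy]germacra-10(14),11(13)-dien-12,8-olide (target)
Conditions: CrCl2 (10 equiv), NiCl2 (0.2 equiv), DMSO, 20 °C, 2 mM, slow addition
Reagents that add atoms: none
Why: Nozaki–Hiyama–Kishi reaction: the alkenyl bromide is activated by nickel, transferred to chromium and added intramolecularly to the aldehyde, which closes the ten-membered ring at C1–C10 and creates the C1 carbinol beside the C10 methylene; the (1S) epimer is expected from closure through the extended conformer that keeps the chromium alkoxide on the outer face of the forming ring, but this is a prediction and any (1R) epimer is removed by chromatography.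

**Compound list**

1 | acrolein (prop-2-enal) | C=CC=O | starting material
2 | 2,3-dibromoprop-1-ene | C=C(Br)CBr | starting material
3 | rac-5-bromohexa-1,5-dien-3-ol | C=CC(O)CC(Br)=C | intermediate
4 | (3S)-5-bromohexa-1,5-dien-3-ol | O[C@H](C=C)CC(Br)=C | intermediate
5 | 2-(bromomethyl)prop-2-enoic acid | C=C(CBr)C(=O)O | starting material
6 | (3S)-5-bromohexa-1,5-dien-3-yl 2-(bromomethyl)prop-2-enoate | C=C(CBr)C(=O)O[C@H](C=C)CC(Br)=C | intermediate (not isolated)
7 | (3S)-5-bromohexa-1,5-dien-3-yl 2-(acetoxymethyl)prop-2-enoate | CC(=O)OCC(=C)C(=O)O[C@H](C=C)CC(Br)=C | intermediate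
8 | [(5S)-5-(2-bromoprop-2-en-1-yl)-2-oxo-2,5-dihydrofuran-3-yl]methyl acetate | CC(=O)OCC1=C[C@H](CC(Br)=C)OC1=O | intermediate
9 | pent-4-yn-1-ol | C#CCCCO | starting material
10 | triethyl(pent-4-yn-1-yloxy)silane | CC[Si](CC)(CC)OCCCC#C | intermediate
11 | dimethyl[(1E)-2-methyl-5-(triethylsilyloxy)pent-1-en-1-yl]alumane | C[Al](C)/C=C(\C)CCCO[Si](CC)(CC)CC | intermediate (not isolated)
12 | (2E)-3-methyl-6-(triethylsilyloxy)hex-2-en-1-ol | OC/C=C(\C)CCCO[Si](CC)(CC)CC | intermediate
13 | {(2R,3R)-3-methyl-3-[3-(triethylsilyloxy)propyl]oxiran-2-yl}methanol | CC[Si](CC)(CC)OCCC[C@@]1(C)O[C@@H]1CO | intermediate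
14 | (2S,3R)-3-methyl-3-[3-(triethylsilyloxy)propyl]oxirane-2-carbaldehyde | CC[Si](CC)(CC)OCCC[C@@]1(C)O[C@@H]1C=O | intermediate
15 | [(3RS,4R,5S)-5-(2-bromoprop-2-en-1-yl)-4-{(2S,3R)-3-methyl-3-[3-(triethylsilyloxy)propyl]oxirane-2-carbonyl}-2-oxooxolan-3-yl]methyl acetate (C7 R, C8 S, trans) | CC(=O)OCC1C(=O)O[C@@H](CC(Br)=C)[C@@H]1C(=O)[C@H]2O[C@]2(C)CCCO[Si](CC)(CC)CC | intermediate
16 | [(3RS,4S,5S)-5-(2-bromoprop-2-en-1-yl)-4-{(R)-hydroxy{(2R,3R)-3-methyl-3-[3-(triethylsilyloxy)propyl]oxiran-2-yl}methyl}-2-oxooxolan-3-yl]methyl acetate (erythro; C6 R) | CC(=O)OCC1C(=O)O[C@@H](CC(Br)=C)[C@@H]1[C@@H](O)[C@H]2O[C@]2(C)CCCO[Si](CC)(CC)CC | intermediate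
17 | angelic acid, (2Z)-2-methylbut-2-enoic acid | OC(=O)/C(C)=C\C | starting material
18 | [(3RS,4R,5S)-5-(2-bromoprop-2-en-1-yl)-4-{(S)-[(2Z)-2-methylbut-2-enoyloxy]{(2R,3R)-3-methyl-3-[3-(triethylsilyloxy)propyl]oxiran-2-yl}methyl}-2-oxooxolan-3-yl]methyl acetate (threo; C6 S) | CC(=O)OCC1C(=O)O[C@@H](CC(Br)=C)[C@@H]1[C@H](OC(=O)/C(C)=C\C)[C@H]2O[C@]2(C)CCCO[Si](CC)(CC)CC | intermediate
19 | [(3RS,4R,5S)-5-(2-bromoprop-2-en-1-yl)-4-{(S)-[(2Z)-2-methylbut-2-enoyloxy][(2R,3R)-3-methyl-3-(3-oxopropyl)oxiran-2-yl]methyl}-2-oxooxolan-3-yl]methyl acetate | CC(=O)OCC1C(=O)O[C@@H](CC(Br)=C)[C@@H]1[C@H](OC(=O)/C(C)=C\C)[C@H]2O[C@]2(C)CCC=O | intermediate (not isolated)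
20 | (S)-[(2S,3R)-2-(2-bromoprop-2-en-1-yl)-4-methylidene-5-oxooxolan-3-yl][(2R,3R)-3-methyl-3-(3-oxopropyl)oxiran-2-yl]methyl (2Z)-2-methylbut-2-enoate | C=C1C(=O)O[C@@H](CC(Br)=C)[C@@H]1[C@H](OC(=O)/C(C)=C\C)[C@H]2O[C@]2(C)CCC=O | intermediate
21 | (1S,4R,5R,6S,7R,8S)-4,5-epoxy-1-hydroxy-6-[(2Z)-2-methylbut-2-enoyloxy]germacra-10(14),11(13)-dien-12,8-olide | C=C1C(=O)O[C@H]2CC(=C)[C@@H](O)CC[C@@]3(C)O[C@@H]3[C@@H](OC(=O)/C(C)=C\C)[C@H]12 | target

**Step count and risks**

Total steps: 13. Longest linear sequence: 9 (steps 1–4 or 5–8, then 9–13).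

Step 9 is the most likely to fail. The excited decatungstate may also abstract hydrogen next to the silyl ether of 14 or at C8–H of 8 (racemisation), and the epoxy acyl radical is untested. The fallback sets out from 14 and returns at 15, and makes the same radical by group transfer instead of hydrogen abstraction. Compound 14 is oxidised (NaClO2, NaH2PO4, 2-methylbut-2-ene) to (2S,3R)-3-methyl-3-[3-(triethylsilyloxy)propyl]oxirane-2-carboxylic acid F1. PhSeSePh and PBu3 convert this into Se-phenyl (2S,3R)-3-methyl-3-[3-(triethylsilyloxy)propyl]oxirane-2-carboselenoate F2. (Me3Si)3SiH and AIBN (benzene, 80 °C, slow addition) then carry the acyl radical in a silyl-radical chain onto 8 and give 15.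

Step 11 is the second risk: Mitsunobu inversion at a hindered carbinol flanked by the oxirane and the lactone ring may be slow, give elimination, or isomerise the angelate. The fallback sets out from 16 and returns at 18, and separates activation from displacement. Compound 16 is treated with ClCH2SO2Cl and pyridine (0 °C) to give the C6 chloromethanesulfonate of alcohol 16 F3. This is displaced with inversion by caesium angelate (17, Cs2CO3, 18-crown-6, toluene, 50 °C); carboxylate alkylation keeps the (Z) geometry and gives 18.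

Step 13 is the third risk: the ring may close with the wrong C1 configuration or as a mixture. The fallback sets out from 20 and returns at 21, and sets C1 by reagent control after ring closure. The closure is run as in step 13 without regard to C1. The product, in the worst case mainly (1R,4R,5R,6S,7R,8S)-4,5-epoxy-1-hydroxy-6-[(2Z)-2-methylbut-2-enoyloxy]germacra-10(14),11(13)-dien-12,8-olide F4, is oxidised with Dess–Martin periodinane to (4R,5R,6S,7R,8S)-4,5-epoxy-6-[(2Z)-2-methylbut-2-enoyloxy]-1-oxogermacra-10(14),11(13)-dien-12,8-olide F5. Reduction with (R)-2-methyl-CBS-oxazaborolidine and catecholborane (toluene, −78 °C), with the 2-substituted alkenyl group as the large substituent, gives the (1S) alcohol 21.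

**Further compounds**

F1 | step 9 | (2S,3R)-3-methyl-3-[3-(triethylsilyloxy)propyl]oxirane-2-carboxylic acid | CC[Si](CC)(CC)OCCC[C@@]1(C)O[C@@H]1C(=O)O
F2 | step 9 | Se-phenyl (2S,3R)-3-methyl-3-[3-(triethylsilyloxy)propyl]oxirane-2-carboselenoate | CC[Si](CC)(CC)OCCC[C@@]1(C)O[C@@H]1C(=O)[Se]c1ccccc1
F3 | step 11 | C6 chloromethanesulfonate of alcohol 16 (6R) | CC(=O)OCC1C(=O)O[C@@H](CC(Br)=C)[C@@H]1[C@@H](OS(=O)(=O)CCl)[C@H]2O[C@]2(C)CCCO[Si](CC)(CC)CC
F4 | step 13 | (1R,4R,5R,6S,7R,8S)-4,5-epoxy-1-hydroxy-6-[(2Z)-2-methylbut-2-enoyloxy]germacra-10(14),11(13)-dien-12,8-olide | C=C1C(=O)O[C@H]2CC(=C)[C@H](O)CC[C@@]3(C)O[C@@H]3[C@@H](OC(=O)/C(C)=C\C)[C@H]12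
F5 | step 13 | (4R,5R,6S,7R,8S)-4,5-epoxy-6-[(2Z)-2-methylbut-2-enoyloxy]-1-oxogermacra-10(14),11(13)-dien-12,8-olide | C=C1C(=O)O[C@H]2CC(=C)C(=O)CC[C@@]3(C)O[C@@H]3[C@@H](OC(=O)/C(C)=C\C)[C@H]12
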